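**Retrosynthetic overview**
1. Target ⇐ one acidolysis that removes two catechol acetonides and one tert-butyl ester from the fully protected benzodioxinone ester.
2. The 1,4-benzodioxin-2-one lactone (the only ring built for the target, closed last) ⇐ phosphine-catalysed α-O-addition/lactonisation between the free catechol of a protected rosmarinate and a methyl 3-arylpropiolate.
3. Protected rosmarinate ⇐ Mitsunobu esterification, with inversion, of an (S)-aryl-lactate with unprotected caffeic acid.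
4. (S)-Aryl-lactate ⇐ benzylic hydrogenolysis of a (2S,3R)-glycidate ⇐ ketone-catalysed (dioxirane) asymmetric epoxidation of a tert-butyl cinnamate; this oxirane is the first ring made and is opened again.
5. Cinnamate and arylpropiolate both ⇐ 5-bromo-2,2-dimethyl-1,3-benzodioxole (Heck; Negishi); the two benzodioxole rings are bought in.

Assumption: 5-bromo-2,2-dimethyl-1,3-benzodioxole is taken as a catalogue compound; all four starting materials are achiral. The target's single stereocentre is (R), and the benzylidene alkene is Z (aryl cis to the ring oxygen).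

**Step 1**
Reactants: 1 5-bromo-2,2-dimethyl-1,3-benzodioxole; 2 tert-butyl acrylate
Product: 3 tert-butyl (2E)-3-(2,2-dimethyl-1,3-benzodioxol-5-yl)prop-2-enoate
Conditions: Pd(OAc)2 (2 mol%), P(o-tol)3 (6 mol%), Et3N, DMF, 100 °C
Reagents that add atoms: none
Why: Mizoroki–Heck arylation of an acrylate with an aryl bromide gives the E-cinnamate through syn-insertion and syn-β-hydride elimination.

**Step 2**
Reactants: 3 tert-butyl (2E)-3-(2,2-dimethyl-1,3-benzodioxol-5-yl)prop-2-enoate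
Product: 4 tert-butyl (2S,3R)-3-(2,2-dimethyl-1,3-benzodioxol-5-yl)oxirane-2-carboxylate
Conditions: 4,5-di-O-acetyl-1,2-O-isopropylidene-β-D-erythro-2,3-hexodiulo-2,6-pyranose (30 mol%), KHSO5 (Oxone), NaHCO3, Bu4NHSO4 (cat.), MeCN/aq. Na2EDTA, 0 °C
Reagents that add atoms: potassium peroxymonosulfate KHSO5 (Oxone), [K+].[O-]S(=O)(=O)OO
Why: Shi asymmetric epoxidation: the chiral dioxirane formed from the D-fructose-derived ketone transfers oxygen through a spiro transition state to one face of the electron-rich trans-cinnamate (the same facial sense that gives (R,R)-oxides from trans-β-methylstyrene), which sets C2 as S and C3 as R.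

**Step 3**
Reactants: 4 tert-butyl (2S,3R)-3-(2,2-dimethyl-1,3-benzodioxol-5-yl)oxirane-2-carboxylate
Product: 5 tert-butyl (2S)-3-(2,2-dimethyl-1,3-benzodioxol-5-yl)-2-hydroxypropanoate
Conditions: H2 (1 atm), 10% Pd/C, EtOAc, rt
Reagents that add atoms: none
Why: Catalytic hydrogenolysis cleaves only the benzylic C3–O bond of the aryl glycidate, so C3 becomes CH2 and the untouched C2–O bond keeps the S configuration.

**Step 4**
Reactants: 5 tert-butyl (2S)-3-(2,2-dimethyl-1,3-benzodioxol-5-yl)-2-hydroxypropanoate; 6 caffeic acid ((2E)-3-(3,4-dihydroxyphenyl)prop-2-enoic acid)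
Product: 7 tert-butyl (2R)-2-{[(2E)-3-(3,4-dihydroxyphenyl)prop-2-enoyl]oxy}-3-(2,2-dimethyl-1,3-benzodioxol-5-yl)propanoate
Conditions: PPh3, DIAD, THF, 0 °C → rt
Reagents that add atoms: none
Why: Mitsunobu esterification: the carboxylic acid (pKa about 4.5) is the only pronucleophile acidic enough to react ahead of the phenols (pKa 9 or higher) and displaces the alkoxyphosphonium of the lactate-type alcohol by SN2, inverting S to R.

**Step 5**
Reactants: 8 methyl propiolate; 1 5-bromo-2,2-dimethyl-1,3-benzodioxole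
Product: 11 methyl 3-(2,2-dimethyl-1,3-benzodioxol-5-yl)prop-2-ynoate, via lithium acetylide 9 (not isolated), via bromozinc acetylide 10 (not isolated)
Conditions: LiN(i-Pr)2, THF, −78 °C; ZnBr2; then 1, Pd(P(t-Bu)3)2 (3 mol%), −78 °C → rt
Reagents that add atoms: none
Why: Negishi alkynylation: the weakly basic zinc acetylide of the propiolate transmetalates cleanly to the arylpalladium bromide, avoiding the amine-induced oligomerisation of propiolates seen under copper/amine coupling conditions.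

**Step 6**
Reactants: 7 tert-butyl (2R)-2-{[(2E)-3-(3,4-dihydroxyphenyl)prop-2-enoyl]oxy}-3-(2,2-dimethyl-1,3-benzodioxol-5-yl)propanoate; 11 methyl 3-(2,2-dimethyl-1,3-benzodioxol-5-yl)prop-2-ynoate
Product: 13 tert-butyl (2R)-3-(2,2-dimethyl-1,3-benzodioxol-5-yl)-2-({(2E)-3-[(3Z)-3-[(2,2-dimethyl-1,3-benzodioxol-5-yl)methylidene]-2-oxo-2,3-dihydro-1,4-benzodioxin-7-yl]prop-2-enoyl}oxy)propanoate, via open-chain Z-enol ether methyl ester 12 (not isolated)
Conditions: P(4-MeOC6H4)3 (20 mol%), PhMe, 100 °C, 11 (1.05 equiv) added over 4 h; then DBU (10 mol%), 5 Å MS, 80 °C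
Reagents that add atoms: none
Why: Proposed new method: the phosphine adds to the β-carbon of alkynoate 11 and the resulting zwitterion is protonated by the more acidic 4-OH of 7 (para to the acrylate, pKa about 9 against about 12 for the 3-OH); within the ion pair that phenoxide attacks the α-carbon of the vinylphosphonium, and proton shift with loss of phosphine gives the Z-α-aryloxycinnamate 12 (aryl trans to the ester), whose neighbouring 3-OH then closes the six-membered aryl lactone by base-catalysed transesterification with methanol trapped on sieves, any E isomer equilibrating to the less strained Z-lactone; the closest known reaction type is the phosphine-catalysed umpolung α-addition of acidic N–H and O–H pronucleophiles to 2-alkynoates without γ-hydrogens, and its tandem use with a free catechol on a 3-arylpropiolate to form a 3-arylidene-1,4-benzodioxin-2-one has not been shown.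

**Step 7**
Reactants: 13 tert-butyl (2R)-3-(2,2-dimethyl-1,3-benzodioxol-5-yl)-2-({(2E)-3-[(3Z)-3-[(2,2-dimethyl-1,3-benzodioxol-5-yl)methylidene]-2-oxo-2,3-dihydro-1,4-benzodioxin-7-yl]prop-2-enoyl}oxy)propanoate
Product: 14 (2R)-3-(3,4-dihydroxyphenyl)-2-({(2E)-3-[(3Z)-3-[(3,4-dihydroxyphenyl)methylidene]-2-oxo-2,3-dihydro-1,4-benzodioxin-7-yl]prop-2-enoyl}oxy)propanoic acid (CNP0141754.1)
Conditions: TFA/H2O (9:1), Ar, 0 °C → rt
Reagents that add atoms: none
Why: Global acidolysis: SN1 cleavage of the tert-butyl ester and hydrolysis of both catechol isopropylidene ketals occur under conditions in which the aryl lactone, the conjugated enol ether, the secondary ester and the stereocentre are stable, and no base or nucleophile that would open the lactone is present.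

**Compound list**
1 | 5-bromo-2,2-dimethyl-1,3-benzodioxole | CC1(C)Oc2ccc(Br)cc2O1 | starting material
2 | tert-butyl acrylate | C=CC(=O)OC(C)(C)C | starting material
3 | tert-butyl (2E)-3-(2,2-dimethyl-1,3-benzodioxol-5-yl)prop-2-enoate | CC(C)(C)OC(=O)/C=C/c1ccc2OC(C)(C)Oc2c1 | intermediate
4 | tert-butyl (2S,3R)-3-(2,2-dimethyl-1,3-benzodioxol-5-yl)oxirane-2-carboxylate | CC(C)(C)OC(=O)[C@H]1O[C@@H]1c1ccc2OC(C)(C)Oc2c1 | intermediate
5 | tert-butyl (2S)-3-(2,2-dimethyl-1,3-benzodioxol-5-yl)-2-hydroxypropanoate | CC(C)(C)OC(=O)[C@@H](O)Cc1ccc2OC(C)(C)Oc2c1 | intermediate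
6 | caffeic acid, (2E)-3-(3,4-dihydroxyphenyl)prop-2-enoic acid | O=C(O)/C=C/c1ccc(O)c(O)c1 | starting material
7 | tert-butyl (2R)-2-{[(2E)-3-(3,4-dihydroxyphenyl)prop-2-enoyl]oxy}-3-(2,2-dimethyl-1,3-benzodioxol-5-yl)propanoate | CC(C)(C)OC(=O)[C@@H](Cc1ccc2OC(C)(C)Oc2c1)OC(=O)/C=C/c1ccc(O)c(O)c1 | intermediate
8 | methyl propiolate | C#CC(=O)OC | starting material
9 | lithium 3-methoxy-3-oxoprop-1-yn-1-ide (lithium acetylide of methyl propiolate) | [Li]C#CC(=O)OC | intermediate
10 | bromo(3-methoxy-3-oxoprop-1-yn-1-yl)zinc | Br[Zn]C#CC(=O)OC | intermediate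
11 | methyl 3-(2,2-dimethyl-1,3-benzodioxol-5-yl)prop-2-ynoate | COC(=O)C#Cc1ccc2OC(C)(C)Oc2c1 | intermediate
12 | methyl (2Z)-2-{4-[(1E)-3-{[(2R)-1-tert-butoxy-3-(2,2-dimethyl-1,3-benzodioxol-5-yl)-1-oxopropan-2-yl]oxy}-3-oxoprop-1-en-1-yl]-2-hydroxyphenoxy}-3-(2,2-dimethyl-1,3-benzodioxol-5-yl)prop-2-enoate | COC(=O)/C(=C/c1ccc2OC(C)(C)Oc2c1)Oc1ccc(/C=C/C(=O)O[C@H](Cc2ccc3OC(C)(C)Oc3c2)C(=O)OC(C)(C)C)cc1O | intermediate
13 | tert-butyl (2R)-3-(2,2-dimethyl-1,3-benzodioxol-5-yl)-2-({(2E)-3-[(3Z)-3-[(2,2-dimethyl-1,3-benzodioxol-5-yl)methylidene]-2-oxo-2,3-dihydro-1,4-benzodioxin-7-yl]prop-2-enoyl}oxy)propanoate | O=C(/C=C/c1ccc2c(c1)OC(=O)/C(=C/c1ccc3OC(C)(C)Oc3c1)O2)O[C@H](Cc1ccc2OC(C)(C)Oc2c1)C(=O)OC(C)(C)C | intermediate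
14 | (2R)-3-(3,4-dihydroxyphenyl)-2-({(2E)-3-[(3Z)-3-[(3,4-dihydroxyphenyl)methylidene]-2-oxo-2,3-dihydro-1,4-benzodioxin-7-yl]prop-2-enoyl}oxy)propanoic acid | O=C(/C=C/c1ccc2c(c1)OC(=O)/C(=C/c1ccc(O)c(O)c1)O2)O[C@H](Cc1ccc(O)c(O)c1)C(=O)O | target

**Totals**
Total steps: 7. Longest linear sequence: 6 (steps 1, 2, 3, 4, 6, 7; step 5 is the side branch).

**Three steps most likely to fail**

Step 6 (the proposed new cascade). Risks are a slow phosphine addition to the electron-rich arylpropiolate, competing β-addition, a second addition at the 3-OH, or incomplete ring closure. The fallback uses known neolignan (8-O-4') chemistry, sets out from 11 and 7, and comes back to the route at 12. Pyrrolidine (MeOH, rt) adds to 11 to give the enamino ester methyl (2E)-3-(2,2-dimethyl-1,3-benzodioxol-5-yl)-3-(pyrrolidin-1-yl)prop-2-enoate F1, which aqueous acetic acid hydrolyses to the β-keto ester methyl 3-(2,2-dimethyl-1,3-benzodioxol-5-yl)-3-oxopropanoate F2. N-Bromosuccinimide then gives methyl 2-bromo-3-(2,2-dimethyl-1,3-benzodioxol-5-yl)-3-oxopropanoate F3. KHCO3 in DMF alkylates the more acidic 4-OH of 7 with F3 (SN2 ether formation) to the keto ether tert-butyl (2R)-3-(2,2-dimethyl-1,3-benzodioxol-5-yl)-2-{[(2E)-3-(4-{[1-(2,2-dimethyl-1,3-benzodioxol-5-yl)-3-methoxy-1,3-dioxopropan-2-yl]oxy}-3-hydroxyphenyl)prop-2-enoyl]oxy}propanoate F4. NaBH4 (MeOH/THF, 0 °C) reduces only the aryl ketone to the benzylic alcohol tert-butyl (2R)-3-(2,2-dimethyl-1,3-benzodioxol-5-yl)-2-{[(2E)-3-(4-{[1-(2,2-dimethyl-1,3-benzodioxol-5-yl)-1-hydroxy-3-methoxy-3-oxopropan-2-yl]oxy}-3-hydroxyphenyl)prop-2-enoyl]oxy}propanoate F5. TsOH (5 mol%) in toluene at 70 °C dehydrates F5 to 12, which is closed to 13 with DBU and 5 Å sieves as in the second stage of step 6.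

Step 2 (asymmetric epoxidation). Risks are acid-lability of the electron-rich aryl glycidate under the aqueous conditions and an ee below about 90%; the facial sense is also assigned here by analogy with the trans-β-methylstyrene case and should be confirmed on 5. The fallback replaces epoxidation by enamine-catalysed α-oxygenation, sets out from 1 and comes back at 5. Heck reaction of 1 with allyl alcohol (Pd(OAc)2, Bu4NCl, NaHCO3, DMF, 80 °C) gives 3-(2,2-dimethyl-1,3-benzodioxol-5-yl)propanal F6. D-Proline (20 mol%) and nitrosobenzene in CHCl3 at 4 °C give (2S)-2-(anilinooxy)-3-(2,2-dimethyl-1,3-benzodioxol-5-yl)propanal F7, reduced in the same flask with NaBH4 to (2S)-2-(anilinooxy)-3-(2,2-dimethyl-1,3-benzodioxol-5-yl)propan-1-ol F8. H2 over Pd/C cleaves the N–O bond to (2S)-3-(2,2-dimethyl-1,3-benzodioxol-5-yl)propane-1,2-diol F9. TEMPO (cat.), NaOCl (cat.) and NaClO2 (MeCN, pH 6.7 phosphate buffer) oxidise only the primary alcohol to (2S)-3-(2,2-dimethyl-1,3-benzodioxol-5-yl)-2-hydroxypropanoic acid F10. tert-Butyl 2,2,2-trichloroacetimidate then esterifies the acid to give 5.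

Step 5 (Negishi coupling of the propiolate zinc reagent with an electron-rich aryl bromide). Risks are decomposition of the metallated propiolate and slow oxidative addition. The fallback builds the alkyne first and carboxylates last, sets out from 1 and comes back at 11. Sonogashira coupling of 1 with ethynyltrimethylsilane (Pd(PPh3)2Cl2, CuI, Et3N, 70 °C) gives [(2,2-dimethyl-1,3-benzodioxol-5-yl)ethynyl]trimethylsilane F11. K2CO3 in MeOH gives 5-ethynyl-2,2-dimethyl-1,3-benzodioxole F12. n-BuLi (THF, −78 °C) gives 5-(lithioethynyl)-2,2-dimethyl-1,3-benzodioxole F13, which methyl chloroformate converts into 11.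

**Further compounds**
F1 | step 6 | methyl (2E)-3-(2,2-dimethyl-1,3-benzodioxol-5-yl)-3-(pyrrolidin-1-yl)prop-2-enoate | COC(=O)/C=C(/N1CCCC1)c1ccc2OC(C)(C)Oc2c1
F2 | step 6 | methyl 3-(2,2-dimethyl-1,3-benzodioxol-5-yl)-3-oxopropanoate | COC(=O)CC(=O)c1ccc2OC(C)(C)Oc2c1
F3 | step 6 | methyl 2-bromo-3-(2,2-dimethyl-1,3-benzodioxol-5-yl)-3-oxopropanoate (racemic) | COC(=O)C(Br)C(=O)c1ccc2OC(C)(C)Oc2c1
F4 | step 6 | tert-butyl (2R)-3-(2,2-dimethyl-1,3-benzodioxol-5-yl)-2-{[(2E)-3-(4-{[1-(2,2-dimethyl-1,3-benzodioxol-5-yl)-3-methoxy-1,3-dioxopropan-2-yl]oxy}-3-hydroxyphenyl)prop-2-enoyl]oxy}propanoate (both epimers at the new carbon) | COC(=O)C(Oc1ccc(/C=C/C(=O)O[C@H](Cc2ccc3OC(C)(C)Oc3c2)C(=O)OC(C)(C)C)cc1O)C(=O)c1ccc2OC(C)(C)Oc2c1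
F5 | step 6 | tert-butyl (2R)-3-(2,2-dimethyl-1,3-benzodioxol-5-yl)-2-{[(2E)-3-(4-{[1-(2,2-dimethyl-1,3-benzodioxol-5-yl)-1-hydroxy-3-methoxy-3-oxopropan-2-yl]oxy}-3-hydroxyphenyl)prop-2-enoyl]oxy}propanoate (diastereomer mixture at the two new carbons) | COC(=O)C(Oc1ccc(/C=C/C(=O)O[C@H](Cc2ccc3OC(C)(C)Oc3c2)C(=O)OC(C)(C)C)cc1O)C(O)c1ccc2OC(C)(C)Oc2c1
F6 | step 2 | 3-(2,2-dimethyl-1,3-benzodioxol-5-yl)propanal | O=CCCc1ccc2OC(C)(C)Oc2c1
F7 | step 2 | (2S)-2-(anilinooxy)-3-(2,2-dimethyl-1,3-benzodioxol-5-yl)propanal | O=C[C@@H](ONc1ccccc1)Cc1ccc2OC(C)(C)Oc2c1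
F8 | step 2 | (2S)-2-(anilinooxy)-3-(2,2-dimethyl-1,3-benzodioxol-5-yl)propan-1-ol | OC[C@@H](ONc1ccccc1)Cc1ccc2OC(C)(C)Oc2c1
F9 | step 2 | (2S)-3-(2,2-dimethyl-1,3-benzodioxol-5-yl)propane-1,2-diol | OC[C@@H](O)Cc1ccc2OC(C)(C)Oc2c1
F10 | step 2 | (2S)-3-(2,2-dimethyl-1,3-benzodioxol-5-yl)-2-hydroxypropanoic acid | OC(=O)[C@@H](O)Cc1ccc2OC(C)(C)Oc2c1
F11 | step 5 | [(2,2-dimethyl-1,3-benzodioxol-5-yl)ethynyl]trimethylsilane | C[Si](C)(C)C#Cc1ccc2OC(C)(C)Oc2c1
F12 | step 5 | 5-ethynyl-2,2-dimethyl-1,3-benzodioxole | C#Cc1ccc2OC(C)(C)Oc2c1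
F13 | step 5 | 5-(lithioethynyl)-2,2-dimethyl-1,3-benzodioxole | [Li]C#Cc1ccc2OC(C)(C)Oc2c1
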